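**Retrosynthetic overview**
- The route rests on the C4 carbonyl of ring C. Its only carbon neighbours are C4a of the hexasubstituted ring A and C3, the carbon bearing the methoxy group, so C4 can be removed as carbon monoxide (cuts C4a–C4 and C4–C3).
- This leaves a mirror-symmetric ring A iodide, with iodine between two protected phenols and the prenyl groups already at the future C6 and C8. The other piece is a ring B ω-methoxyacetophenone that supplies C2, C3 and the OMe group.
- Ring A iodide: phloroglucinol, tris-MOM ether, then three directed ortho-lithiations in a row (prenyl, prenyl, iodine). Ring B ketone: 4-bromocatechol bis-MOM ether, Br/Li exchange, Weinreb acylation.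
- Rings A and B come from commercial arenes. Ring C is the only ring made and is closed last (O1–C2), when acid frees the phenols and one of the two equivalent ortho phenols condenses with the ring B carbonyl.

Key step: step 7

Remark: the target has no stereocentre and no E/Z-isomeric alkene, and the single sp3 centre of the diketone intermediates is enolisable and is drawn without configuration. MOM = CH2OCH3, prenyl = 3-methylbut-2-enyl.

**Step 1**
Reactants: 1 phloroglucinol (benzene-1,3,5-triol, anhydrous)
Product: 2 1,3,5-tris(methoxymethoxy)benzene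
Conditions: NaH (3.6 equiv), MOMCl (3.6 equiv), DMF, 0 °C to rt
Reagents that add atoms: chloromethyl methyl ether (MOMCl), COCCl
Why: Williamson-type O-alkylation, in which the hard, oxocarbenium-like electrophile reacts at oxygen of the sodium phenoxides, so the C-alkylation that soft halides cause with phloroglucinol is avoided.

**Step 2**
Reactants: 2 1,3,5-tris(methoxymethoxy)benzene; 3 prenyl bromide (1-bromo-3-methylbut-2-ene)
Product: 5 1,3,5-tris(methoxymethoxy)-2-(3-methylbut-2-enyl)benzene, via aryllithium 4 (not isolated)
Conditions: n-BuLi (1.1 equiv), THF, 0 °C; then 3 (1.2 equiv), −78 °C to rt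
Reagents that add atoms: none
Why: Directed ortho-metalation, in which each ring CH lies between two coordinating OMOM groups and all three are equivalent, so a single aryllithium forms and attacks the primary carbon of the allylic bromide in an SN2 alkylation.

**Step 3**
Reactants: 5 1,3,5-tris(methoxymethoxy)-2-(3-methylbut-2-enyl)benzene; 3 prenyl bromide
Product: 7 1,3,5-tris(methoxymethoxy)-2,4-bis(3-methylbut-2-enyl)benzene, via aryllithium 6 (not isolated)
Conditions: n-BuLi (1.1 equiv), THF, 0 °C; then 3 (1.2 equiv), −78 °C to rt
Reagents that add atoms: none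
Why: Second directed ortho-metalation and SN2 alkylation, in which the two remaining ring CH are equivalent by symmetry and each still sits between two OMOM groups, so complex-induced deprotonation there should be faster than removal of a benzylic-allylic proton.

**Step 4**
Reactants: 7 1,3,5-tris(methoxymethoxy)-2,4-bis(3-methylbut-2-enyl)benzene
Product: 9 2-iodo-1,3,5-tris(methoxymethoxy)-4,6-bis(3-methylbut-2-enyl)benzene, via aryllithium 8 (not isolated)
Conditions: n-BuLi (1.2 equiv), THF, 0 °C; then ICH2CH2I (1.3 equiv), −78 °C to rt
Reagents that add atoms: 1,2-diiodoethane, ICCI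
Why: Third directed ortho-metalation followed by iodine transfer to the aryllithium, in which the last ring CH is again bracketed by two OMOM groups and 1,2-diiodoethane hands over iodine with loss of ethene without exposing the two alkenes to an electrophilic iodine species.

**Step 5**
Reactants: 10 4-bromocatechol (4-bromobenzene-1,2-diol)
Product: 11 4-bromo-1,2-bis(methoxymethoxy)benzene
Conditions: NaH (2.4 equiv), MOMCl (2.4 equiv), DMF, 0 °C to rt
Reagents that add atoms: chloromethyl methyl ether (MOMCl), COCCl
Why: Williamson-type O-alkylation of both catechol oxygens, which leaves the aryl bromide untouched.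

**Step 6**
Reactants: 11 4-bromo-1,2-bis(methoxymethoxy)benzene; 12 N,2-dimethoxy-N-methylacetamide
Product: 15 1-[3,4-bis(methoxymethoxy)phenyl]-2-methoxyethanone, via aryllithium 13 (not isolated), via lithium hemiaminal alkoxide 14 (not isolated)
Conditions: n-BuLi (1.05 equiv), THF, −78 °C; then 12 (1.1 equiv), −78 to 0 °C; sat. aq. NH4Cl
Reagents that add atoms: none
Why: Bromine–lithium exchange (faster at −78 °C than ortho-metalation) and Weinreb ketone synthesis, in which the chelated adduct 14 lasts until the quench so only one aryl group is taken up, and the ω-methoxy ketone is reached without the carbonyl attack and epoxy-ether formation that accompany methoxide displacement on phenacyl halides.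

**Step 7**
Reactants: 9 2-iodo-1,3,5-tris(methoxymethoxy)-4,6-bis(3-methylbut-2-enyl)benzene; 15 1-[3,4-bis(methoxymethoxy)phenyl]-2-methoxyethanone; 16 carbon monoxide
Product: 19 1-[3,4-bis(methoxymethoxy)phenyl]-2-methoxy-3-[2,4,6-tris(methoxymethoxy)-3,5-bis(3-methylbut-2-enyl)phenyl]propane-1,3-dione, via sodium enolate 17 (not isolated), via sodium diketonate 18 (not isolated)
Conditions: 15 (2.2 equiv), NaN(SiMe3)2 (2.1 equiv), THF, 0 °C; then 9 (1.0 equiv), Pd(dba)2 (5 mol %), 1,3-bis(diphenylphosphino)propane (dppp, 6 mol %), CO (1 atm), THF, 70 °C; sat. aq. NH4Cl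
Reagents that add atoms: none
Why: The dppp complex of zerovalent palladium adds into the C–I bond of 9, and aryl migration onto bound CO follows readily because it pulls the metal out of the pocket formed by the two flanking OMOM groups. Enolate 17 then takes the place of iodide on the aroylpalladium intermediate and reductive elimination closes the C4–C3 bond, so C4a–C4 and C4–C3 arise in one flask; the reaction type is the known palladium-catalysed carbonylative α-arylation of aryl alkyl ketones with aryl iodides, used here on a di-ortho-alkoxy iodide. No ring is closed, and the only new sp3 centre (the future C3, between two carbonyl groups) is enolisable, is left uncontrolled and becomes planar in step 8. The first selectivity needed is CO insertion ahead of direct aryl–enolate coupling, which the substrate secures through its two ortho substituents (they retard reductive elimination from an arylpalladium enolate but speed up CO insertion) and which the CO atmosphere supports. The second is acylation at carbon and not at oxygen of the enolate, which the soft acylpalladium centre favours, while any enol ester formed would be turned by excess 17 into the much more stable diketonate 18. A second equivalent of 17 acts as the base that stores the product as 18, so no free NaN(SiMe3)2 is present to attack CO or the acylpalladium species, and the prenyl groups, meta to the reacting carbon, cannot reach the metal for a Heck-type insertion.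

**Step 8**
Reactants: 19 penta-O-MOM diketone
Product: 21 broussoflavonol B, via pentaphenol diketone 20 (not isolated)
Conditions: HCl (ca. 0.5 M in MeOH), 40 °C, argon
Reagents that add atoms: none
Why: Acid-catalysed transacetalisation to methanol removes the five MOM groups, and in 20 one of the two equivalent ortho phenols adds 6-exo-trig to the ring B carbonyl and loses water to give the aromatic 4-pyranone ring C, as in the closing stage of a Baker–Venkataraman flavone synthesis, while dilute acid at moderate temperature is the usual way to keep ortho-prenyl phenols from closing to chromans.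

**Compound list**
1 | phloroglucinol (benzene-1,3,5-triol) | Oc1cc(O)cc(O)c1 | starting material
2 | 1,3,5-tris(methoxymethoxy)benzene | COCOc1cc(OCOC)cc(OCOC)c1 | intermediate
3 | prenyl bromide (1-bromo-3-methylbut-2-ene) | CC(C)=CCBr | starting material
4 | 2,4,6-tris(methoxymethoxy)phenyllithium | [Li]c1c(OCOC)cc(OCOC)cc1OCOC | intermediate
5 | 1,3,5-tris(methoxymethoxy)-2-(3-methylbut-2-enyl)benzene | COCOc1cc(OCOC)c(CC=C(C)C)c(OCOC)c1 | intermediate
6 | 2,4,6-tris(methoxymethoxy)-3-(3-methylbut-2-enyl)phenyllithium | [Li]c1c(OCOC)cc(OCOC)c(CC=C(C)C)c1OCOC | intermediate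
7 | 1,3,5-tris(methoxymethoxy)-2,4-bis(3-methylbut-2-enyl)benzene | COCOc1cc(OCOC)c(CC=C(C)C)c(OCOC)c1CC=C(C)C | intermediate
8 | 2,4,6-tris(methoxymethoxy)-3,5-bis(3-methylbut-2-enyl)phenyllithium | [Li]c1c(OCOC)c(CC=C(C)C)c(OCOC)c(CC=C(C)C)c1OCOC | intermediate
9 | 2-iodo-1,3,5-tris(methoxymethoxy)-4,6-bis(3-methylbut-2-enyl)benzene | COCOc1c(I)c(OCOC)c(CC=C(C)C)c(OCOC)c1CC=C(C)C | intermediate
10 | 4-bromocatechol (4-bromobenzene-1,2-diol) | Oc1ccc(Br)cc1O | starting material
11 | 4-bromo-1,2-bis(methoxymethoxy)benzene | COCOc1ccc(Br)cc1OCOC | intermediate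
12 | N,2-dimethoxy-N-methylacetamide | COCC(=O)N(C)OC | starting material
13 | 3,4-bis(methoxymethoxy)phenyllithium | [Li]c1ccc(OCOC)c(OCOC)c1 | intermediate
14 | lithium hemiaminal alkoxide from 13 and 12 (racemic) | COCC([O-])(N(C)OC)c1ccc(OCOC)c(OCOC)c1.[Li+] | intermediate
15 | 1-[3,4-bis(methoxymethoxy)phenyl]-2-methoxyethanone | COCC(=O)c1ccc(OCOC)c(OCOC)c1 | intermediate
16 | carbon monoxide | [C-]#[O+] | starting material
17 | sodium enolate of 15 (geometry of no consequence) | COC=C([O-])c1ccc(OCOC)c(OCOC)c1.[Na+] | intermediate
18 | sodium enolate of diketone 19 (geometry of no consequence) | COC(C(=O)c1c(OCOC)c(CC=C(C)C)c(OCOC)c(CC=C(C)C)c1OCOC)=C([O-])c1ccc(OCOC)c(OCOC)c1.[Na+] | intermediate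
19 | 1-[3,4-bis(methoxymethoxy)phenyl]-2-methoxy-3-[2,4,6-tris(methoxymethoxy)-3,5-bis(3-methylbut-2-enyl)phenyl]propane-1,3-dione (racemic, enolisable) | COCOc1ccc(C(=O)C(OC)C(=O)c2c(OCOC)c(CC=C(C)C)c(OCOC)c(CC=C(C)C)c2OCOC)cc1OCOC | intermediate
20 | 1-(3,4-dihydroxyphenyl)-2-methoxy-3-[2,4,6-trihydroxy-3,5-bis(3-methylbut-2-enyl)phenyl]propane-1,3-dione (racemic, enolisable) | COC(C(=O)c1ccc(O)c(O)c1)C(=O)c1c(O)c(CC=C(C)C)c(O)c(CC=C(C)C)c1O | intermediate
21 | broussoflavonol B, 2-(3,4-dihydroxyphenyl)-5,7-dihydroxy-3-methoxy-6,8-bis(3-methylbut-2-enyl)chromen-4-one | COc1c(-c2ccc(O)c(O)c2)oc2c(CC=C(C)C)c(O)c(CC=C(C)C)c(O)c2c1=O | target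

**Step count**
- Total step count: 8
- Longest linear sequence: 6 steps (steps 1, 2, 3, 4, 7, 8)

**The three steps most likely to fail**

**1. Step 7 (key step).**
- Risk: the enolate may capture the crowded aroylpalladium species too slowly. Protodeiodination, direct aryl–enolate coupling or acylation at the enolate oxygen could then take over.
- Fallback: no palladium and no CO are used, and C4 comes from DMF. It sets out from 7 and 15 and comes back at 19.
- Compound 7 is lithiated as in step 4 to aryllithium 8 and quenched with DMF to give 2,4,6-tris(methoxymethoxy)-3,5-bis(3-methylbut-2-enyl)benzaldehyde F1.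
- Ketone 15 is converted with LiN(iPr)2 in THF at −78 °C into its lithium enolate F2. This adds to F1 in an aldol reaction to give the β-hydroxy ketone 1-[3,4-bis(methoxymethoxy)phenyl]-3-hydroxy-2-methoxy-3-[2,4,6-tris(methoxymethoxy)-3,5-bis(3-methylbut-2-enyl)phenyl]propan-1-one F3. It forms as a mixture of diastereomers, which is of no consequence.
- Oxidation of the benzylic alcohol with Dess–Martin periodinane and NaHCO3 in CH2Cl2 gives 19.

**2. Step 8.**
- Risk: a freed phenol may add under acid catalysis to a neighbouring prenyl double bond (chroman formation) before all five acetals are gone. Methanol may also cleave the diketone in a retro-Claisen sense before ring C closes.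
- Fallback: deprotection and ring closure are separated, and no strong Brønsted acid is used. It sets out from 19 and comes back at 20, which is now isolated, and from there reaches 21.
- Me3SiOTf and 2,2'-bipyridyl in MeCN at 0 °C to rt exchange each aryl MOM ether for an aryl silyl ether under buffered conditions. This gives the pentakis(trimethylsilyl) ether of the diketone F4.
- Water at neutral pH hydrolyses F4 to 20.
- Ring C is then closed in NaOAc-buffered acetic acid at 80 °C, a medium too weakly acidic to protonate a trisubstituted alkene, to give 21.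

**3. Step 4.**
- Risk: deprotonation at the doubly activated ArCH2–CH= positions may compete, or metalation of the last, buttressed ring CH may stay incomplete. Either would leave material that is hard to separate from the iodide.
- Fallback: the aryl anion is made by halogen–metal exchange, and the prenyl groups come from cross-coupling. No deprotonation is carried out next to a prenyl group. It sets out from 2 and comes back at aryllithium 8, and so at 9.
- N-Bromosuccinimide (1 equiv, MeCN, 0 °C) gives 2-bromo-1,3,5-tris(methoxymethoxy)benzene F5.
- N-Iodosuccinimide (2.2 equiv, MeCN) fills the two remaining, still triply activated positions to give 2-bromo-4,6-diiodo-1,3,5-tris(methoxymethoxy)benzene F6.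
- A double Stille coupling with tributyl(3-methylbut-2-enyl)stannane and Pd(PPh3)4 in DMF at 90 °C engages the C–I bonds ahead of the C–Br bond. It gives 2-bromo-1,3,5-tris(methoxymethoxy)-4,6-bis(3-methylbut-2-enyl)benzene F7.
- n-BuLi in THF at −78 °C effects bromine–lithium exchange to 8, which is quenched with 1,2-diiodoethane as in step 4 to give 9.

**Further compounds**
F1 | step 7 | 2,4,6-tris(methoxymethoxy)-3,5-bis(3-methylbut-2-enyl)benzaldehyde | O=Cc1c(OCOC)c(CC=C(C)C)c(OCOC)c(CC=C(C)C)c1OCOC
F2 | step 7 | lithium enolate of 15 (geometry of no consequence) | COC=C([O-])c1ccc(OCOC)c(OCOC)c1.[Li+]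
F3 | step 7 | 1-[3,4-bis(methoxymethoxy)phenyl]-3-hydroxy-2-methoxy-3-[2,4,6-tris(methoxymethoxy)-3,5-bis(3-methylbut-2-enyl)phenyl]propan-1-one (racemic mixture of diastereomers) | COCOc1ccc(C(=O)C(OC)C(O)c2c(OCOC)c(CC=C(C)C)c(OCOC)c(CC=C(C)C)c2OCOC)cc1OCOC
F4 | step 8 | 1-[3,4-bis(trimethylsilyloxy)phenyl]-2-methoxy-3-[2,4,6-tris(trimethylsilyloxy)-3,5-bis(3-methylbut-2-enyl)phenyl]propane-1,3-dione | COC(C(=O)c1ccc(O[Si](C)(C)C)c(O[Si](C)(C)C)c1)C(=O)c1c(O[Si](C)(C)C)c(CC=C(C)C)c(O[Si](C)(C)C)c(CC=C(C)C)c1O[Si](C)(C)C
F5 | step 4 | 2-bromo-1,3,5-tris(methoxymethoxy)benzene | COCOc1cc(OCOC)c(Br)c(OCOC)c1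
F6 | step 4 | 2-bromo-4,6-diiodo-1,3,5-tris(methoxymethoxy)benzene | COCOc1c(Br)c(OCOC)c(I)c(OCOC)c1I
F7 | step 4 | 2-bromo-1,3,5-tris(methoxymethoxy)-4,6-bis(3-methylbut-2-enyl)benzene | COCOc1c(Br)c(OCOC)c(CC=C(C)C)c(OCOC)c1CC=C(C)C
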